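**Plan**

- Retrosynthesis: ring A carbons are numbered C1′ (acyl-bearing) to C6′. The three isopropyl ethers (C5–O, C7–O, C2′–O) are cut first, then the C1′–C(=O) bond (Friedel–Crafts acylation). Ring A is then cut at C5′–C6′, C3′–C4′ and C1′–C6′ into a 3-alkoxy-2-methylcyclobutenone and a methoxyalkyne. The alkyne arm is cut at CH2–C(sp) (Stille) and C8–CH2 (bromomethylation), and the chromanone at C4–C4a and O1–C2.
- Forward order: the benzene ring of the chromanone is bought as 2-methylresorcinol and its third oxygen is introduced para to the methyl. The pyranone ring is closed onto that oxygen, which fixes the methyl at C6 and leaves C8 free. The propargyl arm is attached, ring A is built last by benzannulation, then acylated and unmasked.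
- Enabling feature: ring A is a phloroglucinol ring in which only the C4′ oxygen is methylated, lying between C3′–Me and C5′–CH2 (the link to C8 of the chromanone), with C6′–OH next to a carbon (C1′) that is still unsubstituted before acylation. C4′ and C5′ map onto the two carbons of a methoxyalkyne; C6′, C1′, C2′ and C3′ map onto the four ring carbons of a 3-alkoxy-2-methylcyclobutenone.
- Stereochemistry: the single stereocentre (C2 of the acyl chain, R) is bought as (2R)-2-methylbutanoic acid, introduced in the penultimate step and never exposed to base.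

Key step: step 10

Assumption: (2R)-2-methylbutanoic acid is taken as purchasable in enantiopure form, and the ethers that must fall at the end (C5–O, C7–O, C2′–O) are chosen as isopropyl ethers, because BCl3 removes a secondary alkyl ether without needing a neighbouring carbonyl while the C4′ methyl ether stays.

**Route**

Step 1
Reactants: 1 1-ethoxyprop-1-yne; 2 acetyl chloride
Product: 4 3-ethoxy-2-methylcyclobut-2-en-1-one, via ketene 3 (not isolated)
Conditions: Et3N, Et2O, 0 °C → rt (slow addition of 2)
Reagents that add atoms: none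
Why: Dehydrochlorination of 2 releases ketene 3, which should undergo the [2+2] cycloaddition of a ketene with an ynol ether; the alkyne carbon remote from oxygen attacks the ketene carbonyl carbon, so the methyl ends at C2 and the ethoxy group at C3.

Step 2
Reactants: 4 3-ethoxy-2-methylcyclobut-2-en-1-one
Product: 5 3-hydroxy-2-methylcyclobut-2-en-1-one (enol form of 2-methylcyclobutane-1,3-dione)
Conditions: 1 M HCl aq, THF, rt
Reagents that add atoms: water, O
Why: Acid hydrolysis of the vinylogous ester (addition of water at C3, loss of ethanol) should give the strongly acidic 1,3-dione, handled as its enol.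

Step 3
Reactants: 5 3-hydroxy-2-methylcyclobut-2-en-1-one
Product: 6 2-methyl-3-(propan-2-yloxy)cyclobut-2-en-1-one
Conditions: i-PrOH, TsOH·H2O (cat.), PhH, reflux (Dean–Stark)
Reagents that add atoms: propan-2-ol, CC(C)O
Why: Acid-catalysed enol etherification of a cyclic 1,3-dione (the vinylogous counterpart of a Fischer esterification) with azeotropic removal of water; the two carbonyls are equivalent, so a single enol ether should form, and it carries the isopropyl group that BCl3 can later remove from the C2′ oxygen.

Step 4
Reactants: 7 2-methylbenzene-1,3-diol (2-methylresorcinol)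
Product: 8 2-methyl-1,3-di(propan-2-yloxy)benzene
Conditions: 2-bromopropane, K2CO3, DMF, 70 °C
Reagents that add atoms: 2-bromopropane, CC(C)Br
Why: Williamson etherification of both phenols; isopropyl ethers should tolerate the later Brønsted-acidic, palladium and thermal steps and leave the ring C–H para to the methyl as the only unhindered site for step 5.

Step 5
Reactants: 8 2-methyl-1,3-di(propan-2-yloxy)benzene
Product: 10 4-methyl-3,5-di(propan-2-yloxy)phenol, via arylboronate 9 (not isolated)
Conditions: B2pin2, [Ir(OMe)(cod)]2 (1.5 mol %), dtbpy (3 mol %), THF, 80 °C; then KHSO5 (as 2KHSO5·KHSO4·K2SO4), acetone/H2O, rt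
Reagents that add atoms: potassium peroxymonosulfate, [K+].OOS([O-])(=O)=O
Why: Iridium-catalysed aromatic C–H borylation is sterically controlled and should go to the only ring C–H without an ortho substituent (para to the methyl), and oxidation of the C–B bond then gives the phenol.

Step 6
Reactants: 10 4-methyl-3,5-di(propan-2-yloxy)phenol; 11 3-methylbut-2-enoic acid
Product: 12 2,2,6-trimethyl-5,7-di(propan-2-yloxy)chroman-4-one
Conditions: P2O5 in MeSO3H (1:10 w/w), 45 °C
Reagents that add atoms: none
Why: Friedel–Crafts acylation ortho to the free hydroxyl by the activated acid, then intramolecular oxa-Michael closure of that hydroxyl onto the β,β-dimethyl enone; because the only free oxygen is the one para to the methyl, the methyl can end only at C6 and C8 stays open.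

Step 7
Reactants: 12 2,2,6-trimethyl-5,7-di(propan-2-yloxy)chroman-4-one
Product: 13 8-(bromomethyl)-2,2,6-trimethyl-5,7-di(propan-2-yloxy)chroman-4-one
Conditions: (CH2O)n, 33% HBr in AcOH, rt; used crude
Reagents that add atoms: formaldehyde (as paraformaldehyde), C=O; hydrogen bromide, Br
Why: Bromomethylation (Blanc-type electrophilic hydroxymethylation, then OH-to-Br exchange) should occur at C8, the single free ring position, which is activated by the ortho C7 ether, the ortho ring oxygen and the para C5 ether.

Step 8
Reactants: 14 2-chloro-1,1-dimethoxyethane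
Product: 16 tributyl(methoxyethynyl)stannane, via lithium methoxyacetylide 15 (not isolated)
Conditions: Et2NH, n-BuLi, THF, 0 °C (gives LiNEt2, 3.1 equiv); 14, 0 °C → rt; then Bu3SnCl, −78 °C → rt
Reagents that add atoms: tributyltin chloride, CCCC[Sn](Cl)(CCCC)CCCC
Why: Threefold action of the amide base (β-elimination of methoxide, elimination of HCl, deprotonation of methoxyacetylene) should give acetylide 15, which is stannylated at carbon; this is the usual one-flask entry to metalated alkoxyacetylenes from chloroacetaldehyde acetals.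

Step 9
Reactants: 13 8-(bromomethyl)-2,2,6-trimethyl-5,7-di(propan-2-yloxy)chroman-4-one; 16 tributyl(methoxyethynyl)stannane
Product: 17 8-(3-methoxyprop-2-yn-1-yl)-2,2,6-trimethyl-5,7-di(propan-2-yloxy)chroman-4-one
Conditions: Pd(PPh3)4 (5 mol %), PhMe, 70 °C; chromatography on Et3N-deactivated silica
Reagents that add atoms: none
Why: Stille coupling: zerovalent palladium inserts into the benzylic C–Br bond, the alkynyl group transfers from tin faster than butyl, and reductive elimination forms the CH2–C(sp) bond under neutral conditions that should spare the ketone and the acid-sensitive ynol ether.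

Step 10
Reactants: 6 2-methyl-3-(propan-2-yloxy)cyclobut-2-en-1-one; 17 8-(3-methoxyprop-2-yn-1-yl)-2,2,6-trimethyl-5,7-di(propan-2-yloxy)chroman-4-one
Product: 22 8-{[6-hydroxy-2-methoxy-3-methyl-4-(propan-2-yloxy)phenyl]methyl}-2,2,6-trimethyl-5,7-di(propan-2-yloxy)chroman-4-one, via vinylketene 18 (not isolated), via vinylcyclobutenone 19 (not isolated), via dienylketene 20 (not isolated), via cyclohexadienone 21 (not isolated)
Conditions: 6 (1.5 equiv), PhMe, 110 °C, sealed tube
Reagents that add atoms: none
Why: Heating should open 6 by 4π electrocyclic ring opening to vinylketene 18, whose ketene carbon is attacked by the alkyne carbon of 17 that bears the CH2 group (the carbon β to OMe); the [2+2] adduct 19 then opens (4π) to dienylketene 20, closes by 6π electrocyclization to cyclohexadienone 21 and tautomerizes to phenol 22. The closest known reaction is the Danheiser benzannulation of cyclobutenones with alkoxyalkynes, which gives resorcinol monoethers; the 3-alkoxy group of 6 only supplies the third ring oxygen. Ring A is closed by the thermal disrotatory 6π electrocyclization that forms C1′–C6′, after the [2+2] step has made C5′–C6′ and C3′–C4′ through a transient four-membered ring. No stereocentre is created that survives: the quaternary carbon of 19 is lost on ring opening, and the side-chain centre is not yet present. The selectivity needed is the orientation of the ketene–alkyne union, and the polarization of the ynol ether secures it, placing OMe at C4′ (meta to the new hydroxyl), CH2 at C5′ and leaving C1′ as the one unsubstituted carbon. Side reactions should be limited because all other hydroxyls are isopropyl ethers, so the ketene meets no O–H group at the outset, and because a methoxyalkyne has no β-hydrogen for thermal retro-ene loss of an alkene.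

Step 11
Reactants: 22 8-{[6-hydroxy-2-methoxy-3-methyl-4-(propan-2-yloxy)phenyl]methyl}-2,2,6-trimethyl-5,7-di(propan-2-yloxy)chroman-4-one; 23 (2R)-2-methylbutanoic acid
Product: 25 8-{[6-hydroxy-2-methoxy-3-methyl-5-[(2R)-2-methylbutanoyl]-4-(propan-2-yloxy)phenyl]methyl}-2,2,6-trimethyl-5,7-di(propan-2-yloxy)chroman-4-one, via acid chloride 24 (not isolated)
Conditions: 23, (COCl)2, DMF (cat.), CH2Cl2, 0 °C → rt, evaporate; then 22, TiCl4 (2.2 equiv), CH2Cl2, −78 → −20 °C
Reagents that add atoms: none
Why: Friedel–Crafts acylation, directed by the titanium phenoxide of the C6′ hydroxyl to C1′, the only unsubstituted aromatic carbon in the molecule (ortho to the C6′ and C2′ oxygens, para to the C4′ methoxy group); the acid chloride is made and used without base, so no ketene can form and the R centre of 23 should be carried over unchanged.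

Step 12
Reactants: 25 8-{[6-hydroxy-2-methoxy-3-methyl-5-[(2R)-2-methylbutanoyl]-4-(propan-2-yloxy)phenyl]methyl}-2,2,6-trimethyl-5,7-di(propan-2-yloxy)chroman-4-one
Product: 26 5,7-dihydroxy-8-{[2,4-dihydroxy-6-methoxy-5-methyl-3-[(2R)-2-methylbutanoyl]phenyl]methyl}-2,2,6-trimethylchroman-4-one
Conditions: BCl3 (8 equiv), CH2Cl2, −78 → 0 °C; then H2O
Reagents that add atoms: none
Why: Lewis-acid dealkylation: BCl3 should cleave the three isopropyl aryl ethers through O–B coordination and loss of the secondary alkyl group as 2-chloropropane, whereas the C4′ methyl ether, which has no carbonyl neighbour for chelation and would need SN2 attack at methyl, should persist at 0 °C or below; the stereocentre is not involved.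

**Compound list**

1 | 1-ethoxyprop-1-yne | CCOC#CC | starting material
2 | acetyl chloride | CC(Cl)=O | starting material
3 | ketene (ethenone) | C=C=O | intermediate
4 | 3-ethoxy-2-methylcyclobut-2-en-1-one | CCOC1=C(C)C(=O)C1 | intermediate
5 | 3-hydroxy-2-methylcyclobut-2-en-1-one (enol form of 2-methylcyclobutane-1,3-dione) | CC1=C(O)CC1=O | intermediate
6 | 2-methyl-3-(propan-2-yloxy)cyclobut-2-en-1-one | CC(C)OC1=C(C)C(=O)C1 | intermediate
7 | 2-methylbenzene-1,3-diol (2-methylresorcinol) | Cc1c(O)cccc1O | starting material
8 | 2-methyl-1,3-di(propan-2-yloxy)benzene | Cc1c(OC(C)C)cccc1OC(C)C | intermediate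
9 | 4,4,5,5-tetramethyl-2-[4-methyl-3,5-di(propan-2-yloxy)phenyl]-1,3,2-dioxaborolane | Cc1c(OC(C)C)cc(cc1OC(C)C)B1OC(C)(C)C(C)(C)O1 | intermediate
10 | 4-methyl-3,5-di(propan-2-yloxy)phenol | Cc1c(OC(C)C)cc(O)cc1OC(C)C | intermediate
11 | 3-methylbut-2-enoic acid (3,3-dimethylacrylic acid) | CC(C)=CC(O)=O | starting material
12 | 2,2,6-trimethyl-5,7-di(propan-2-yloxy)chroman-4-one | CC(C)Oc1cc2OC(C)(C)CC(=O)c2c(OC(C)C)c1C | intermediate
13 | 8-(bromomethyl)-2,2,6-trimethyl-5,7-di(propan-2-yloxy)chroman-4-one | CC(C)Oc1c(CBr)c2OC(C)(C)CC(=O)c2c(OC(C)C)c1C | intermediate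
14 | 2-chloro-1,1-dimethoxyethane (chloroacetaldehyde dimethyl acetal) | COC(CCl)OC | starting material
15 | lithium methoxyacetylide | [Li]C#COC | intermediate
16 | tributyl(methoxyethynyl)stannane | CCCC[Sn](CCCC)(CCCC)C#COC | intermediate
17 | 8-(3-methoxyprop-2-yn-1-yl)-2,2,6-trimethyl-5,7-di(propan-2-yloxy)chroman-4-one | COC#CCc1c(OC(C)C)c(C)c(OC(C)C)c2C(=O)CC(C)(C)Oc12 | intermediate
18 | 2-methyl-3-(propan-2-yloxy)buta-1,3-dien-1-one (vinylketene) | C=C(OC(C)C)C(C)=C=O | intermediate
19 | racemic 3-methoxy-4-methyl-4-[1-(propan-2-yloxy)ethenyl]-2-{[2,2,6-trimethyl-4-oxo-5,7-di(propan-2-yloxy)chroman-8-yl]methyl}cyclobut-2-en-1-one | COC1=C(Cc2c(OC(C)C)c(C)c(OC(C)C)c3C(=O)CC(C)(C)Oc23)C(=O)C1(C)C(=C)OC(C)C | intermediate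
20 | (3E)-3-methoxy-4-methyl-5-(propan-2-yloxy)-2-{[2,2,6-trimethyl-4-oxo-5,7-di(propan-2-yloxy)chroman-8-yl]methyl}hexa-1,3,5-trien-1-one (dienylketene) | O=C=C(Cc1c(OC(C)C)c(C)c(OC(C)C)c2C(=O)CC(C)(C)Oc12)/C(OC)=C(C)\C(=C)OC(C)C | intermediate
21 | 3-methoxy-4-methyl-5-(propan-2-yloxy)-2-{[2,2,6-trimethyl-4-oxo-5,7-di(propan-2-yloxy)chroman-8-yl]methyl}cyclohexa-2,4-dien-1-one | COC1=C(Cc2c(OC(C)C)c(C)c(OC(C)C)c3C(=O)CC(C)(C)Oc23)C(=O)CC(OC(C)C)=C1C | intermediate
22 | 8-{[6-hydroxy-2-methoxy-3-methyl-4-(propan-2-yloxy)phenyl]methyl}-2,2,6-trimethyl-5,7-di(propan-2-yloxy)chroman-4-one | CC(C)Oc1cc(O)c(Cc2c(OC(C)C)c(C)c(OC(C)C)c3C(=O)CC(C)(C)Oc23)c(OC)c1C | intermediate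
23 | (2R)-2-methylbutanoic acid | CC[C@@H](C)C(O)=O | starting material
24 | (2R)-2-methylbutanoyl chloride | CC[C@@H](C)C(Cl)=O | intermediate
25 | 8-{[6-hydroxy-2-methoxy-3-methyl-5-[(2R)-2-methylbutanoyl]-4-(propan-2-yloxy)phenyl]methyl}-2,2,6-trimethyl-5,7-di(propan-2-yloxy)chroman-4-one | CC[C@@H](C)C(=O)c1c(OC(C)C)c(C)c(OC)c(Cc2c(OC(C)C)c(C)c(OC(C)C)c3c2OC(C)(C)CC3=O)c1O | intermediate
26 | 5,7-dihydroxy-8-{[2,4-dihydroxy-6-methoxy-5-methyl-3-[(2R)-2-methylbutanoyl]phenyl]methyl}-2,2,6-trimethylchroman-4-one (CNP0303209.1) | CC[C@@H](C)C(=O)c1c(O)c(C)c(OC)c(Cc2c(O)c(C)c(O)c3c2OC(C)(C)CC3=O)c1O | target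

**Step count and risks**

Total step count: 12. Longest linear sequence: 8 steps (7 → 8 → 10 → 12 → 13 → 17 → 22 → 25 → 26; steps 4, 5, 6, 7, 9, 10, 11, 12).

Steps most likely to fail:

Step 10. The push–pull (vinylogous ester) cyclobutenone may open too slowly, so that the ynol ether is lost by thermal decomposition or hydration before it is captured; a second vinylketene may also acylate the new phenol. The fallback gives up the benzannulation and forms the C5′–CH2 bond by Friedel–Crafts benzylation of a preformed ring A. It sets out from bromide 13 and from 7. Diol 7 is mono-O-methylated (MeI, K2CO3, acetone) to 3-methoxy-2-methylphenol F1 and O-isopropylated (2-bromopropane, K2CO3, DMF) to 1-methoxy-2-methyl-3-(propan-2-yloxy)benzene F2. This is borylated as in step 5 to 2-[3-methoxy-4-methyl-5-(propan-2-yloxy)phenyl]-4,4,5,5-tetramethyl-1,3,2-dioxaborolane F3 and oxidized to 3-methoxy-4-methyl-5-(propan-2-yloxy)phenol F4. Phenol F4 is then C-benzylated with 13 (ZnCl2, CH2Cl2, 0 °C) ortho to its hydroxyl; attack next to the smaller methoxy group is expected to prevail, and the isomer from attack next to the isopropoxy group would have to be separated. The fallback comes back to the route at 22.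

Step 11. The Lewis acid may strip isopropyl groups before acylation is complete, may provoke ipso attack at C5′ with cleavage of the methylene bridge, or may erode the configuration by enolization of the metal-bound ketone. The fallback avoids any Lewis acid. It sets out from 22, which is esterified at the C6′ hydroxyl with 23 (Steglich esterification: EDC·HCl, DMAP cat., CH2Cl2, 0 °C) to give 3-methoxy-4-methyl-5-(propan-2-yloxy)-2-{[2,2,6-trimethyl-4-oxo-5,7-di(propan-2-yloxy)chroman-8-yl]methyl}phenyl (2R)-2-methylbutanoate F5. A photo-Fries rearrangement (hν 254 nm, MeCN, rt) should then move the acyl group within the radical pair to C1′, the only free ortho position, without touching the stereocentre. The fallback comes back to the route at 25.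

Step 7. The reactive benzylic bromide may alkylate unreacted 12 to a diarylmethane, and HBr may remove the chelated C5 isopropyl group. The fallback introduces the carbon stepwise. It sets out from 12, which is formylated at C8 (Rieche formylation: Cl2CHOMe, SnCl4, CH2Cl2, −20 °C; chosen because Vilsmeier conditions would also attack the enolizable C4 ketone) to 2,2,6-trimethyl-4-oxo-5,7-di(propan-2-yloxy)chromane-8-carbaldehyde F6. The aldehyde is reduced in the presence of the ketone with NaBH(OAc)3 (PhH, reflux) to 8-(hydroxymethyl)-2,2,6-trimethyl-5,7-di(propan-2-yloxy)chroman-4-one F7, which is converted with PBr3 (Et2O, 0 °C) into the bromide. The fallback comes back to the route at 13.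

**Further compounds**

F1 | step 10 | 3-methoxy-2-methylphenol | COc1cccc(O)c1C
F2 | step 10 | 1-methoxy-2-methyl-3-(propan-2-yloxy)benzene | COc1cccc(OC(C)C)c1C
F3 | step 10 | 2-[3-methoxy-4-methyl-5-(propan-2-yloxy)phenyl]-4,4,5,5-tetramethyl-1,3,2-dioxaborolane | COc1cc(cc(OC(C)C)c1C)B1OC(C)(C)C(C)(C)O1
F4 | step 10 | 3-methoxy-4-methyl-5-(propan-2-yloxy)phenol | COc1cc(O)cc(OC(C)C)c1C
F5 | step 11 | 3-methoxy-4-methyl-5-(propan-2-yloxy)-2-{[2,2,6-trimethyl-4-oxo-5,7-di(propan-2-yloxy)chroman-8-yl]methyl}phenyl (2R)-2-methylbutanoate | CC[C@@H](C)C(=O)Oc1cc(OC(C)C)c(C)c(OC)c1Cc1c(OC(C)C)c(C)c(OC(C)C)c2C(=O)CC(C)(C)Oc12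
F6 | step 7 | 2,2,6-trimethyl-4-oxo-5,7-di(propan-2-yloxy)chromane-8-carbaldehyde | CC(C)Oc1c(C=O)c2OC(C)(C)CC(=O)c2c(OC(C)C)c1C
F7 | step 7 | 8-(hydroxymethyl)-2,2,6-trimethyl-5,7-di(propan-2-yloxy)chroman-4-one | CC(C)Oc1c(CO)c2OC(C)(C)CC(=O)c2c(OC(C)C)c1C
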